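The lactone is disconnected at C7=C11: the α-methylene lactone is traced to a butenolide fused to the cyclohexene ring at C7–C8. An intramolecular Horner–Wadsworth–Emmons olefination of a C8-O-phosphonoacetate onto a C7 ketone forms the C7=C11 bond and closes the five-membered lactone ring in one operation. It exploits the 1,3-trans oxygens on C6 and C8 flanking C7, which map onto the C3 and C5 hydroxyls of shikimic acid, whose C4 hydroxyl becomes the ketone. The precursor is a 5-alkyl-10-methylcyclohexene with a C6 silyl ether, a C7 ketone and a C8 diethylphosphonoacetate, its C4 side-chain stereocentre installed earlier by a stereospecific boron-to-carbon migration.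

Key step: step 16

Remark: atoms carry the numbering of the target throughout (cyclohexene ring C5–C10 with methyl C14 on C10; lactone carbons C11, C12, C13 on C7 with the ring oxygen on C8; side chain C4–C1 with methyl C15 on C4). BDA = 2,3-dimethoxybutane-2,3-diyl acetal bridging O7 and O8; Cb = N,N-diisopropylcarbamoyl; pin = pinacolato. The two silyl ethers are chosen to differ (TBS on O6, TBDPS on O1) so that O6 can be freed alone after the key step.

Step 1
Reactants: 1 shikimic acid
Product: 2 methyl shikimate BDA acetal (trans O7/O8 diol bridged, both acetal carbons S, C6 hydroxyl free)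
Conditions: butane-2,3-dione, HC(OMe)3, CSA (cat.), MeOH, reflux
Reagents that add atoms: butane-2,3-dione CC(=O)C(C)=O; methanol CO
Why: Fischer esterification and butane-2,3-diacetal formation run in the same acidic methanol, and the diacetal selects the trans-diequatorial O7/O8 diol (two axial, anomerically stabilised methoxy groups) over the cis O6/O7 pair, so no stereocentre of 1 is touched.

Step 2
Reactants: 2 methyl shikimate BDA acetal
Product: 3 BDA-protected diol (C14 hydroxymethyl on C10, C6 hydroxyl free)
Conditions: i-Bu2AlH (3.5 equiv), CH2Cl2, −78 → 0 °C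
Reagents that add atoms: none
Why: 1,2-reduction of an α,β-unsaturated ester by an aluminium hydride should give the allylic alcohol and leave the acetal alone.

Step 3
Reactants: 3 BDA-protected diol
Product: 5 C14 allylic chloride (C6 hydroxyl free), via C14 allylic mesylate 4 (not isolated)
Conditions: MsCl (1.1 equiv), 2,4,6-collidine, LiCl, DMF, 0 °C
Reagents that add atoms: lithium chloride [Li+].[Cl-]
Why: the primary allylic hydroxyl is sulfonylated much faster than the flanked secondary one and the mesylate is displaced in situ by chloride (SN2 substitution of an allylic sulfonate).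

Step 4
Reactants: 5 C14 allylic chloride
Product: 6 C10-methyl allylic alcohol (BDA on O7/O8, C6 hydroxyl free)
Conditions: LiEt3BH (2.5 equiv), THF, 0 °C → rt
Reagents that add atoms: none
Why: SN2 hydride displacement of a primary allylic chloride by a trialkylborohydride completes the reduction of the carboxyl carbon to the C14 methyl group, the free hydroxyl only consuming one equivalent of hydride.

Step 5
Reactants: 6 C10-methyl allylic alcohol
Product: 7 enone (C6 ketone conjugated with C5=C10, BDA on O7/O8)
Conditions: Dess–Martin periodinane, CH2Cl2, 0 °C → rt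
Reagents that add atoms: none
Why: Dess–Martin oxidation of the secondary allylic alcohol gives the enone, and the β-oxygen on C8 is held equatorial by the trans-fused dioxane, which disfavours β-elimination.

Step 6
Reactants: 7 enone
Product: 8 5-iodo enone
Conditions: I2 (2 equiv), pyridine/CH2Cl2 (1:1), rt
Reagents that add atoms: iodine II
Why: α-iodination of an enone with iodine and pyridine (conjugate addition of pyridine, iodination of the enolate, elimination) places iodine on C5, the only α-carbon of the enone.

Step 7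
Reactants: 8 5-iodo enone
Product: 9 (6S)-5-iodo allylic alcohol (C6 hydroxyl cis to O7 and trans to O8, as in shikimic acid)
Conditions: Li[HB(s-Bu)3], THF, −78 °C
Reagents that add atoms: none
Why: 1,2-reduction by a bulky trialkylborohydride (conjugate addition is blocked by the β-methyl group), which should approach C6 along the pseudo-equatorial trajectory on the face opposite to O7, the pseudo-axial path being hindered by the axial C8–H, and so give the pseudo-axial alcohol cis to O7, an outcome that allylic 1,2-strain with the vinylic iodine also favours.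

Step 8
Reactants: 9 (6S)-5-iodo allylic alcohol
Product: 10 C6 TBS ether of the vinyl iodide
Conditions: TBSOTf, 2,6-lutidine, CH2Cl2, −78 → 0 °C
Reagents that add atoms: tert-butyldimethylsilyl trifluoromethanesulfonate CC(C)(C)[Si](C)(C)OS(=O)(=O)C(F)(F)F
Why: silylation of a hindered secondary alcohol with a silyl triflate under buffered conditions that should leave the acetal intact.

Step 9
Reactants: 11 butane-1,4-diol
Product: 12 4-[(tert-butyldiphenylsilyl)oxy]butan-1-ol
Conditions: TBDPSCl (1 equiv), imidazole, 11 (4 equiv), THF, 0 °C → rt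
Reagents that add atoms: tert-butyl(chloro)diphenylsilane CC(C)(C)[Si](Cl)(c1ccccc1)c1ccccc1
Why: statistical monosilylation of a symmetrical diol used in excess.

Step 10
Reactants: 12 4-[(tert-butyldiphenylsilyl)oxy]butan-1-ol
Product: 13 4-[(tert-butyldiphenylsilyl)oxy]butyl N,N-diisopropylcarbamate
Conditions: i-Pr2NC(O)Cl, Et3N, CH2Cl2, reflux
Reagents that add atoms: N,N-diisopropylcarbamoyl chloride CC(C)N(C(C)C)C(Cl)=O
Why: O-carbamoylation of a primary alcohol gives the carbamate needed for sparteine-mediated α-lithiation.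

Step 11
Reactants: 13 carbamate; 14 methylboronic acid pinacol ester (MeBpin)
Product: 17 (S)-tert-butyl{[4-(4,4,5,5-tetramethyl-1,3,2-dioxaborolan-2-yl)pentyl]oxy}diphenylsilane, via α-lithiated carbamate 15 (not isolated), via lithium boronate complex 16 (not isolated)
Conditions: s-BuLi, (−)-sparteine, Et2O, −78 °C; 14, −78 °C; MgBr2·OEt2, reflux
Reagents that add atoms: none
Why: lithiation–borylation, in which s-BuLi/(−)-sparteine removes the pro-S proton, the lithium compound is borylated with retention and methyl then migrates from boron to carbon with inversion as the carbamate leaves (1,2-metallate rearrangement), which sets the future C4 as S.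

Step 12
Reactants: 10 C6 TBS ether of the vinyl iodide; 17 (S)-boronic ester
Product: 21 coupled cyclohexene (C5 bears the (S)-5-(TBDPS-oxy)pentan-2-yl chain, C6 OTBS, BDA on O7/O8), via C5 vinyllithium 18 (not isolated), via lithium alkenylboronate complex 19 (not isolated), via β-iodo boronic ester 20 (not isolated)
Conditions: t-BuLi (2.1 equiv), THF, −78 °C; 17, −78 → 0 °C; I2, MeOH/THF, −78 °C; NaOMe, MeOH, −78 °C → rt
Reagents that add atoms: none
Why: Zweifel olefination, in which iodine–lithium exchange gives the C5 vinyllithium, this forms a boronate complex with 17, iodination triggers 1,2-migration of the secondary alkyl group from boron to C5 with retention at C4, and methoxide then expels boron and the tertiary C10 iodide to give the C5=C10 alkene (a syn or ionisation-assisted elimination, as cyclic alkenyllithium partners require).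

Step 13
Reactants: 21 coupled cyclohexene
Product: 22 C7,C8-diol (C6 OTBS, C1 OTBDPS)
Conditions: TFA/H2O (9:1), CH2Cl2, 0 °C, 10 min
Reagents that add atoms: none
Why: acid hydrolysis of the butane-2,3-diacetal, during which the hindered secondary TBS ether and the primary TBDPS ether should survive the brief exposure and the neighbouring oxygen on C7 disfavours ionisation at allylic C6.

Step 14
Reactants: 22 C7,C8-diol; 23 diethylphosphonoacetic acid
Product: 24 C8 diethylphosphonoacetate (C7 hydroxyl free)
Conditions: DCC, DMAP (cat.), CH2Cl2, 0 °C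
Reagents that add atoms: none
Why: Steglich esterification, selective for the C8 hydroxyl because it lies next to the C9 methylene whereas the C7 hydroxyl is flanked by C8 and the silyloxy-bearing C6 (the order of reactivity known for 3-O-silyl shikimates).

Step 15
Reactants: 24 C8 diethylphosphonoacetate
Product: 25 C7 ketone with C8 phosphonoacetate and C6 OTBS
Conditions: Dess–Martin periodinane, CH2Cl2, 0 °C → rt
Reagents that add atoms: none
Why: Dess–Martin oxidation under near-neutral conditions converts the remaining secondary alcohol into the ketone and should not epimerise C6 or C8.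

Step 16
Reactants: 25 C7 ketone with C8 phosphonoacetate
Product: 26 fused butenolide (C7=C11, lactone C12 to O8, C6 OTBS)
Conditions: LiCl (3 equiv), DBU (1.1 equiv), MeCN, 0 °C
Reagents that add atoms: none
Why: DBU deprotonates the lithium-chelated phosphonoacetate, the carbanion adds to the C7 ketone, and the oxaphosphetane collapses with loss of diethyl phosphate to give the C7=C11 double bond (intramolecular Horner–Wadsworth–Emmons olefination under Masamune–Roush conditions). The closest known reaction type is the conversion of α-(phosphonoacetoxy) ketones into fused butenolides. The lactone ring closes in the 5-exo-trig mode, the carbanion attacking the carbonyl carbon while the C=O bond stays outside the forming ring. No stereocentre is created, since C7 becomes trigonal and is set later in step 18. The step needs site selectivity for the phosphonate methylene over the C6–H and C8–H of the ketone, which the much higher acidity of the chelated phosphonoacetate and the fast five-membered closure should secure. It also needs C6 and C8 to keep their configuration, for which an amine base, a single equivalent of it and a cold, short reaction are chosen.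

Step 17
Reactants: 26 fused butenolide
Product: 27 C6-hydroxy butenolide (C1 OTBDPS retained)
Conditions: HF·pyridine, pyridine, THF, 0 °C → rt
Reagents that add atoms: none
Why: fluoride desilylation under buffered, non-basic conditions should remove the secondary TBS ether faster than the more acid-stable primary TBDPS ether and cannot deprotonate the butenolide.

Step 18
Reactants: 27 C6-hydroxy butenolide
Product: 28 cis-fused saturated lactone (7S; H7 cis to O6, C11 cis to O8), C6 hydroxyl free
Conditions: [Ir(cod)(PCy3)(py)]PF6 (5 mol %), H2 (1 atm), CH2Cl2, 0 °C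
Reagents that add atoms: none
Why: hydroxyl-directed homogeneous hydrogenation, in which the cationic iridium complex binds the C6 hydroxyl and delivers both hydrogens to C7=C11 from the hydroxyl face, so that C11 ends up trans to O6 and cis to O8 (cis ring fusion), while the more hindered tetrasubstituted C5=C10 alkene should react more slowly.

Step 19
Reactants: 28 cis-fused saturated lactone
Product: 32 α-methylene lactone with free C6 hydroxyl, via dilithium alkoxide enolate 29 (not isolated), via C11 Mannich base 30 (not isolated), via trimethylammonium iodide 31 (not isolated)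
Conditions: LiN(i-Pr)2 (2.3 equiv), THF, −78 °C; CH2=NMe2+ I−, −78 → 0 °C; MeI, MeOH, rt; NaHCO3 (aq), CH2Cl2, rt
Reagents that add atoms: dimethylmethyleneiminium iodide C=[N+](C)C.[I-]
Why: Mannich aminomethylation of the lactone enolate (the C6 alkoxide is carried as a spectator), N-quaternisation and E1cB elimination install the C11=C13 methylene, the standard route to α-methylene-γ-lactones.

Step 20
Reactants: 32 α-methylene lactone with free C6 hydroxyl; 33 (R)-2-methylbutanoic acid
Product: 35 C6 (R)-2-methylbutanoate (C1 OTBDPS), via (R,R)-2-methylbutanoic anhydride 34 (not isolated)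
Conditions: 33 (3 equiv), DCC (1.5 equiv), CH2Cl2, 0 °C; then 32, DMAP, pyridine, rt
Reagents that add atoms: none
Why: acylation of the hindered C6 alcohol by the preformed symmetrical anhydride under DMAP catalysis, a method that transfers α-branched acyl groups without racemisation of the α-carbon.

Step 21
Reactants: 35 C6 (R)-2-methylbutanoate
Product: 36 target CNP0291605.2
Conditions: HF·pyridine, THF, rt
Reagents that add atoms: none
Why: fluoride cleavage of the primary TBDPS ether under mildly acidic conditions that should spare the α-methylene lactone and the ester.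

Compound list

1 | shikimic acid, (3R,4S,5R)-3,4,5-trihydroxycyclohex-1-ene-1-carboxylic acid | OC(=O)C1=C[C@@H](O)[C@@H](O)[C@H](O)C1 | starting material
2 | methyl shikimate with the trans O7/O8 diol bridged as (S,S)-BDA acetal, C6 hydroxyl free | COC(=O)C1=C[C@@H](O)[C@H]2O[C@](C)(OC)[C@@](C)(OC)O[C@@H]2C1 | intermediate
3 | BDA-protected diol, C14 hydroxymethyl on C10 | OCC1=C[C@@H](O)[C@H]2O[C@](C)(OC)[C@@](C)(OC)O[C@@H]2C1 | intermediate
4 | C14 allylic mesylate of 3 (not isolated) | CS(=O)(=O)OCC1=C[C@@H](O)[C@H]2O[C@](C)(OC)[C@@](C)(OC)O[C@@H]2C1 | intermediate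
5 | C14 allylic chloride | ClCC1=C[C@@H](O)[C@H]2O[C@](C)(OC)[C@@](C)(OC)O[C@@H]2C1 | intermediate
6 | C10-methyl allylic alcohol, BDA on O7/O8 | CC1=C[C@@H](O)[C@H]2O[C@](C)(OC)[C@@](C)(OC)O[C@@H]2C1 | intermediate
7 | enone, C6 ketone, C5=C10 | CC1=CC(=O)[C@H]2O[C@](C)(OC)[C@@](C)(OC)O[C@@H]2C1 | intermediate
8 | 5-iodo enone | CC1=C(I)C(=O)[C@H]2O[C@](C)(OC)[C@@](C)(OC)O[C@@H]2C1 | intermediate
9 | (6S)-5-iodo allylic alcohol, C6 hydroxyl cis to O7 | CC1=C(I)[C@@H](O)[C@H]2O[C@](C)(OC)[C@@](C)(OC)O[C@@H]2C1 | intermediate
10 | C6 TBS ether of 9 | CC1=C(I)[C@@H](O[Si](C)(C)C(C)(C)C)[C@H]2O[C@](C)(OC)[C@@](C)(OC)O[C@@H]2C1 | intermediate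
11 | butane-1,4-diol | OCCCCO | starting material
12 | 4-[(tert-butyldiphenylsilyl)oxy]butan-1-ol | OCCCCO[Si](c1ccccc1)(c1ccccc1)C(C)(C)C | intermediate
13 | 4-[(tert-butyldiphenylsilyl)oxy]butyl N,N-diisopropylcarbamate | CC(C)N(C(C)C)C(=O)OCCCCO[Si](c1ccccc1)(c1ccccc1)C(C)(C)C | intermediate
14 | methylboronic acid pinacol ester, 2,4,4,5,5-pentamethyl-1,3,2-dioxaborolane | CB1OC(C)(C)C(C)(C)O1 | starting material
15 | (S)-α-lithiated carbamate, sparteine complex (not isolated) | [Li][C@H](OC(=O)N(C(C)C)C(C)C)CCCO[Si](c1ccccc1)(c1ccccc1)C(C)(C)C | intermediate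
16 | lithium methyl(pinacolato)boronate complex of 15 (not isolated) | [Li+].C[B-]1(OC(C)(C)C(C)(C)O1)[C@H](OC(=O)N(C(C)C)C(C)C)CCCO[Si](c2ccccc2)(c2ccccc2)C(C)(C)C | intermediate
17 | (S)-tert-butyl{[4-(4,4,5,5-tetramethyl-1,3,2-dioxaborolan-2-yl)pentyl]oxy}diphenylsilane | C[C@H](B1OC(C)(C)C(C)(C)O1)CCCO[Si](c2ccccc2)(c2ccccc2)C(C)(C)C | intermediate
18 | C5 vinyllithium from 10 (not isolated) | CC1=C([Li])[C@@H](O[Si](C)(C)C(C)(C)C)[C@H]2O[C@](C)(OC)[C@@](C)(OC)O[C@@H]2C1 | intermediate
19 | lithium alkenyl(sec-alkyl)(pinacolato)boronate complex (not isolated) | [Li+].CC1=C([B-]3(OC(C)(C)C(C)(C)O3)[C@@H](C)CCCO[Si](c4ccccc4)(c4ccccc4)C(C)(C)C)[C@@H](O[Si](C)(C)C(C)(C)C)[C@H]2O[C@](C)(OC)[C@@](C)(OC)O[C@@H]2C1 | intermediate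
20 | β-iodo boronic ester, C10 iodide and C5 boronate, both transient centres unassigned and destroyed in the elimination (not isolated) | CC1(I)C(B3OC(C)(C)C(C)(C)O3)([C@@H](C)CCCO[Si](c4ccccc4)(c4ccccc4)C(C)(C)C)[C@@H](O[Si](C)(C)C(C)(C)C)[C@H]2O[C@](C)(OC)[C@@](C)(OC)O[C@@H]2C1 | intermediate
21 | coupled cyclohexene: C5 carries the (S)-5-(TBDPS-oxy)pentan-2-yl chain (C4 S), C6 OTBS, BDA on O7/O8 | CC1=C([C@@H](C)CCCO[Si](c3ccccc3)(c3ccccc3)C(C)(C)C)[C@@H](O[Si](C)(C)C(C)(C)C)[C@H]2O[C@](C)(OC)[C@@](C)(OC)O[C@@H]2C1 | intermediate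
22 | C7,C8-diol, C6 OTBS trans to O8, C1 OTBDPS | CC1=C([C@@H](C)CCCO[Si](c2ccccc2)(c2ccccc2)C(C)(C)C)[C@@H](O[Si](C)(C)C(C)(C)C)[C@@H](O)[C@H](O)C1 | intermediate
23 | diethylphosphonoacetic acid | OC(=O)CP(=O)(OCC)OCC | starting material
24 | C8 diethylphosphonoacetate, C7 hydroxyl free | CCOP(=O)(OCC)CC(=O)O[C@@H]1CC(C)=C([C@@H](C)CCCO[Si](c2ccccc2)(c2ccccc2)C(C)(C)C)[C@@H](O[Si](C)(C)C(C)(C)C)[C@H]1O | intermediate
25 | C7 ketone with C8 diethylphosphonoacetate and C6 OTBS (O6 and O8 trans) | CCOP(=O)(OCC)CC(=O)O[C@@H]1CC(C)=C([C@@H](C)CCCO[Si](c2ccccc2)(c2ccccc2)C(C)(C)C)[C@@H](O[Si](C)(C)C(C)(C)C)C1=O | intermediate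
26 | fused butenolide, C7=C11, lactone closed on O8, C6 OTBS | O=C1C=C2[C@H](O[Si](C)(C)C(C)(C)C)C([C@@H](C)CCCO[Si](c3ccccc3)(c3ccccc3)C(C)(C)C)=C(C)C[C@H]2O1 | intermediate
27 | C6-hydroxy butenolide | O=C1C=C2[C@H](O)C([C@@H](C)CCCO[Si](c3ccccc3)(c3ccccc3)C(C)(C)C)=C(C)C[C@H]2O1 | intermediate
28 | cis-fused saturated lactone (7S), C6 hydroxyl trans to C11 | O=C1C[C@H]2[C@H](O)C([C@@H](C)CCCO[Si](c3ccccc3)(c3ccccc3)C(C)(C)C)=C(C)C[C@H]2O1 | intermediate
29 | dilithium C6-alkoxide lactone enolate (not isolated) | [Li+].[Li+].[O-]C1=C[C@H]2[C@H]([O-])C([C@@H](C)CCCO[Si](c3ccccc3)(c3ccccc3)C(C)(C)C)=C(C)C[C@H]2O1 | intermediate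
30 | C11 (dimethylamino)methyl lactone, C11 epimers (not isolated) | CN(C)CC1C(=O)O[C@@H]2CC(C)=C([C@@H](C)CCCO[Si](c3ccccc3)(c3ccccc3)C(C)(C)C)[C@@H](O)[C@H]12 | intermediate
31 | trimethylammonium iodide of 30 (not isolated) | C[N+](C)(C)CC1C(=O)O[C@@H]2CC(C)=C([C@@H](C)CCCO[Si](c3ccccc3)(c3ccccc3)C(C)(C)C)[C@@H](O)[C@H]12.[I-] | intermediate
32 | α-methylene lactone, C6 hydroxyl free, C1 OTBDPS | C=C1C(=O)O[C@@H]2CC(C)=C([C@@H](C)CCCO[Si](c3ccccc3)(c3ccccc3)C(C)(C)C)[C@@H](O)[C@H]12 | intermediate
33 | (R)-2-methylbutanoic acid | OC(=O)[C@H](C)CC | starting material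
34 | (R,R)-2-methylbutanoic anhydride (not isolated) | CC[C@@H](C)C(=O)OC(=O)[C@H](C)CC | intermediate
35 | C6 (R)-2-methylbutanoate, C1 OTBDPS | C=C1C(=O)O[C@@H]2CC(C)=C([C@@H](C)CCCO[Si](c3ccccc3)(c3ccccc3)C(C)(C)C)[C@@H](OC(=O)[C@H](C)CC)[C@H]12 | intermediate
36 | CNP0291605.2, (4S,6S,7R,8R) with (R)-2-methylbutanoate on O6, cis-fused α-methylene-γ-lactone on C7/C8, primary alcohol at C1 | C=C1C(=O)O[C@@H]2CC(C)=C([C@@H](C)CCCO)[C@@H](OC(=O)[C@H](C)CC)[C@H]12 | target

Total step count: 21. Longest linear sequence: 18 steps from shikimic acid (steps 1–8 and 12–21); steps 9–11 make the side-chain boronic ester.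

Steps most likely to fail

Step 12. Boronate formation and the 1,2-shift onto the fully substituted C5 may be too slow for steric reasons, so that the vinyllithium is merely protonated or the complex is iodinated back to the vinyl iodide. The fallback sets out from 10 and returns at 21. Pent-4-yn-1-ol is silylated (TBDPSCl, imidazole) to tert-butyl(pent-4-yn-1-yloxy)diphenylsilane F1. Copper-catalysed α-selective hydroboration (CuCl, N-heterocyclic carbene ligand, NaOt-Bu, B2pin2, MeOH) converts it into the 1,1-disubstituted alkenylboronic ester F2. Suzuki–Miyaura coupling of this boronate with 10 (Pd(dppf)Cl2, Cs2CO3, DMF/H2O, 60 °C), a coupling that tolerates the hindered site, gives the 5-(alk-1-en-2-yl) diene F3. Asymmetric hydrogenation of its side-chain 1,1-disubstituted alkene with a cationic iridium phosphine–oxazoline complex [Ir(cod)(PHOX)][B(C6H3(CF3)2)4] under H2, the ligand enantiomer being chosen for the 4S product, leads back to 21. This catalyst class leaves the tetrasubstituted ring alkene alone.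

Step 16. The base may epimerise C6 or C8 of the doubly oxygenated ketone, or deprotonate the γ-position (C8) of the butenolide once formed, before olefination is complete. The fallback sets out from 22 and returns at 26. The C8 hydroxyl is acylated with bromoacetyl bromide and pyridine at −40 °C to give the C8 bromoacetate F4. Dess–Martin oxidation gives the C7 ketone F5. An intramolecular Reformatsky reaction with activated zinc in THF closes the lactone under non-basic conditions to the cis-fused C7-hydroxy lactone F6. Dehydration (SOCl2, pyridine, 0 °C) then gives 26.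

Step 18. The C6 hydroxyl is allylic to both alkenes, so over-reduction of C5=C10 or incomplete facial control may occur. The fallback sets out from 26 and returns at 28. Ligand-controlled copper hydride conjugate reduction of the silyl ether 26 (Cu(OAc)2, chiral bisphosphine, polymethylhydrosiloxane, t-BuOH, toluene) does not touch the isolated tetrasubstituted alkene. The ligand enantiomer is chosen to deliver hydride to the C7 face syn to O6, which gives the cis-fused saturated lactone silyl ether F7. HF·pyridine then removes the C6 silyl group to give 28.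

Further compounds

F1 | step 12 | tert-butyl(pent-4-yn-1-yloxy)diphenylsilane | C#CCCCO[Si](c1ccccc1)(c1ccccc1)C(C)(C)C
F2 | step 12 | tert-butyl{[4-(4,4,5,5-tetramethyl-1,3,2-dioxaborolan-2-yl)pent-4-en-1-yl]oxy}diphenylsilane | C=C(CCCO[Si](c1ccccc1)(c1ccccc1)C(C)(C)C)B1OC(C)(C)C(C)(C)O1
F3 | step 12 | diene: 21 with a C4=C15 methylene in place of the C4 stereocentre | CC1=C(C(=C)CCCO[Si](c3ccccc3)(c3ccccc3)C(C)(C)C)[C@@H](O[Si](C)(C)C(C)(C)C)[C@H]2O[C@](C)(OC)[C@@](C)(OC)O[C@@H]2C1
F4 | step 16 | C8 bromoacetate of diol 22, C7 hydroxyl free | BrCC(=O)O[C@@H]1CC(C)=C([C@@H](C)CCCO[Si](c2ccccc2)(c2ccccc2)C(C)(C)C)[C@@H](O[Si](C)(C)C(C)(C)C)[C@H]1O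
F5 | step 16 | C7 ketone with C8 bromoacetate and C6 OTBS | BrCC(=O)O[C@@H]1CC(C)=C([C@@H](C)CCCO[Si](c2ccccc2)(c2ccccc2)C(C)(C)C)[C@@H](O[Si](C)(C)C(C)(C)C)C1=O
F6 | step 16 | cis-fused C7-hydroxy lactone (C7 hydroxyl cis to O6, C11 cis to O8), C6 OTBS | O=C1C[C@@]2(O)[C@H](O[Si](C)(C)C(C)(C)C)C([C@@H](C)CCCO[Si](c3ccccc3)(c3ccccc3)C(C)(C)C)=C(C)C[C@H]2O1
F7 | step 18 | cis-fused saturated lactone (7R) with C6 OTBS | O=C1C[C@H]2[C@H](O[Si](C)(C)C(C)(C)C)C([C@@H](C)CCCO[Si](c3ccccc3)(c3ccccc3)C(C)(C)C)=C(C)C[C@H]2O1
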